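**Target:** 1α,19-diacetoxy-6-hydroxy-15-oxo-6,7-seco-ent-kaur-16-en-7,20-olide (CNP0105570.2). This is a paper route; nothing here has been run.

## Retrosynthetic overview

1. The exocyclic enone comes from α-methylenation of a 17-nor 15-ketone; the free 6-OH is unmasked last from a TBS ether.
2. Key disconnection: C13–C14 and C8–C15 together. A SmI2-generated enal radical anion reacts at its β-carbon (C13) with the CH2 terminus (C14) of an α-methylene spirolactone, and the resulting C8 enolate closes onto the aldehyde. Rings C and D form in one step.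
3. The α-methylene spirolactone (lactone ring B) comes from C9–C10 allylic alkylation of a ring-A 2-formyl ketone with a Morita–Baylis–Hillman carbonate, then reduction and lactonisation.
4. Ring A comes from a catalytic enantioselective Diels–Alder reaction of a 2-silyloxydiene with methacrolein (sets C4 and C5), then C10 formylation.
5. Ring order: A, then lactone B, then C and D together.

Assumption: ent-kaurane numbering (C1–C20) is used for all intermediates, and the chiral catalyst of step 3 is taken in the enantiomeric form whose stereochemical model gives the configuration drawn; the opposite form is used if the sense turns out reversed. The catalyst of step 8 is used as the pseudo-enantiomer that delivers the drawn configuration.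

## Route

Step 1
Reactants: 1 (tert-butyldimethylsilyloxy)acetaldehyde; 2 1-(triphenylphosphoranylidene)propan-2-one
Product: 3 (E)-5-[(tert-butyldimethylsilyl)oxy]pent-3-en-2-one
Conditions: CH2Cl2, rt
Reagents that add atoms: none
Why: Wittig olefination with a stabilised ylide gives the (E)-enone.

Step 2
Reactants: 3 (E)-5-[(tert-butyldimethylsilyl)oxy]pent-3-en-2-one
Product: 4 (E)-1-[(tert-butyldimethylsilyl)oxy]-4-[(triisopropylsilyl)oxy]penta-2,4-diene
Conditions: TIPSOTf, Et3N, Et2O, 0 °C
Reagents that add atoms: triisopropylsilyl trifluoromethanesulfonate, CC(C)[Si](C(C)C)(C(C)C)OS(=O)(=O)C(F)(F)F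
Why: Soft enolisation (silyl triflate/amine) at the methyl group gives the cross-conjugated 2-silyloxydiene with the (E)-alkene retained.

Step 3
Reactants: 4 the silyloxydiene; 5 methacrolein
Product: 6 (1R,2S)-2-{[(tert-butyldimethylsilyl)oxy]methyl}-1-methyl-4-[(triisopropylsilyl)oxy]cyclohex-3-ene-1-carbaldehyde
Conditions: (R)-3,3-diphenyl-1-(o-tolyl)tetrahydro-1H,3H-pyrrolo[1,2-c][1,3,2]oxazaborole protonated with HNTf2 (10 mol%), CH2Cl2, −78 to −40 °C
Reagents that add atoms: none
Why: Catalytic enantioselective Diels–Alder reaction; the 2-silyloxy and 1-alkyl groups direct the regiochemistry, the formyl-endo transition state places CHO (C19) cis to CH2OTBS (C6), the oxazaborolidinium shields one face of the enal and so sets C4 and C5, and the enol ether is left regiodefined toward C10.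

Step 4
Reactants: 6 the cycloadduct
Product: 8 (1R,2R)-2-{[(tert-butyldimethylsilyl)oxy]methyl}-3-(hydroxymethylidene)-1-methyl-4-oxocyclohexane-1-carbaldehyde, via keto acetal 7 (not isolated)
Conditions: HC(OMe)3, TMSOTf (20 mol%), CH2Cl2, −78 °C; then 1 M aq. HCl, THF, 0 °C
Reagents that add atoms: trimethyl orthoformate, COC(OC)OC; water, O
Why: Mukaiyama-type alkylation of the regiodefined silyl enol ether by the dimethoxycarbenium ion (the hindered C19 aldehyde is inert under silyl triflate catalysis) puts the one-carbon unit C20 on C10 only, and hydrolysis of the β-keto acetal gives the enolised 2-formyl ketone.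

Step 5
Reactants: 9 pent-4-enal; 10 3,3-dimethoxyprop-1-ene (3 equiv)
Product: 11 (E)-6,6-dimethoxyhex-4-enal
Conditions: second-generation Grubbs catalyst (H2IMes)(PCy3)Cl2Ru=CHPh (2 mol%), CH2Cl2, 40 °C
Reagents that add atoms: none
Why: Olefin cross-metathesis of a terminal alkene with an acrolein acetal is (E)-selective and delivers the masked enal (C13, C16, C15).

Step 6
Reactants: 11 (E)-6,6-dimethoxyhex-4-enal; 12 methyl acrylate
Product: 13 methyl (E)-3-hydroxy-8,8-dimethoxy-2-methylideneoct-6-enoate (racemic)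
Conditions: DABCO (1 equiv), neat in excess 12, rt, 5 d
Reagents that add atoms: none
Why: Morita–Baylis–Hillman reaction of an aliphatic aldehyde builds the 2-(hydroxyalkyl)acrylate that carries C7, C8, C9 and C14.

Step 7
Reactants: 13 the Morita–Baylis–Hillman alcohol
Product: 14 methyl (E)-3-[(tert-butoxycarbonyl)oxy]-8,8-dimethoxy-2-methylideneoct-6-enoate (racemic)
Conditions: Boc2O, DMAP (10 mol%), CH2Cl2, 0 °C to rt
Reagents that add atoms: di-tert-butyl dicarbonate, CC(C)(C)OC(=O)OC(=O)OC(C)(C)C
Why: O-acylation gives the allylic carbonate needed for Lewis-base-catalysed substitution.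

Step 8
Reactants: 8 the 2-formyl ketone; 14 the carbonate (1.5 equiv)
Product: 15 methyl (3S,6E)-3-[(1S,2R,3R)-2-{[(tert-butyldimethylsilyl)oxy]methyl}-1,3-diformyl-3-methyl-6-oxocyclohexyl]-8,8-dimethoxy-2-methylideneoct-6-enoate
Conditions: hydroquinine or hydroquinidine 1,4-phthalazinediyl diether, (DHQ)2PHAL or (DHQD)2PHAL (10 mol% of the appropriate pseudo-enantiomer), PhCF3/toluene, rt
Reagents that add atoms: none
Why: Lewis-base-catalysed allylic alkylation of a Morita–Baylis–Hillman carbonate (SN2′–SN2′); both enantiomers of 14 converge on one allyl-ammonium ion, the cinchona catalyst sets C9, and the enol carbon C10 is attacked anti to the neighbouring CH2OTBS group, which sets the quaternary C10.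

Step 9
Reactants: 15 the alkylation product
Product: 17 keto spirolactone (11-{[(tert-butyldimethylsilyl)oxy]methyl}-5-[(3E)-5,5-dimethoxypent-3-en-1-yl]-10-(hydroxymethyl)-10-methyl-4-methylidene-2-oxaspiro[5.5]undecane-3,7-dione, stereocentres as in 15), via diol 16 (not isolated)
Conditions: NaBH4, MeOH/CH2Cl2, −78 °C, AcOH quench; then PPTS (cat.), toluene, 4 Å MS, 60 °C
Reagents that add atoms: none
Why: Chemoselective borohydride reduction of the two aldehydes (ketone and acrylate untouched at −78 °C), then acid-catalysed lactonisation of the C20 alcohol onto the acrylate ester; with C1 still a ketone, only the 7,20-lactone can form (C19–OH would need an eight-membered ring).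

Step 10
Reactants: 17 the keto spirolactone
Product: 18 the 1-hydroxy spirolactone (7-hydroxy-2-oxaspiro[5.5]undecan-3-one corresponding to 17; 1-OH cis to C20)
Conditions: NaBH4, CeCl3·7H2O, MeOH/THF, −78 °C; AcOH quench at −78 °C
Reagents that add atoms: none
Why: Luche reduction; hydride adds axially, anti to the axial C20 CH2O group of the chair in which C9 is equatorial, giving the equatorial 1-OH cis to C20 without 1,4-reduction of the methylene lactone, and the cold acidic quench avoids acyl migration to a 1,7-lactone.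

Step 11
Reactants: 18 the 1,19-diol
Product: 20 (2E)-enal diacetate (1,19-di-O-acetate of 18 with the side chain ending in CH=CH–CHO), via diacetate acetal 19 (not isolated)
Conditions: Ac2O, pyridine, DMAP (cat.), CH2Cl2, rt; then 5% aq. oxalic acid, THF, rt
Reagents that add atoms: acetic anhydride, CC(=O)OC(C)=O; water, O
Why: Acetylation fixes the 1α- and 19-acetates of the target, and mild hydrolysis of the allylic dimethyl acetal releases the (E)-enal without touching the TBS ether.

Step 12
Reactants: 20 the enal α-methylene lactone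
Product: 21 1α,19-diacetoxy-6-[(tert-butyldimethylsilyl)oxy]-15-hydroxy-17-nor-6,7-seco-ent-kauran-7,20-olide (either C15 epimer)
Conditions: SmI2 (2.2 equiv, slow addition), LiBr, t-BuOH (1.0 equiv), THF, −78 to −40 °C
Reagents that add atoms: none
Why: Proposed new method: SmI2 reduces the enal to an allylic ketyl whose β-carbon C13, now nucleophilic, adds 6-endo to the CH2 terminus C14 of the acrylate unit through a chair in which C10 and the enol side chain are both equatorial (sets C13 trans to C10); a second electron gives the C8 samarium lactone enolate, tert-butanol returns the enol(ate) to the C15 aldehyde, and the enolate closes ring D by aldol addition on the only face the two-carbon tether reaches (sets C8); the closest known chemistry is the SmI2 ketyl–Michael–aldol cascade on unsaturated lactones and the reductive β,β′-cyclisation of tethered Michael acceptors.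

Step 13
Reactants: 21 the 15-alcohol
Product: 22 1α,19-diacetoxy-6-[(tert-butyldimethylsilyl)oxy]-15-oxo-17-nor-6,7-seco-ent-kauran-7,20-olide
Conditions: Dess–Martin periodinane, NaHCO3, CH2Cl2, rt
Reagents that add atoms: none
Why: Dess–Martin oxidation of the hindered secondary alcohol converges both C15 epimers on the ketone; C8 is quaternary, so no epimerisation is possible.

Step 14
Reactants: 22 the 15-ketone
Product: 24 the 6-O-TBS ether of the target, via Mannich base 23 (not isolated)
Conditions: (Me2N)2CH2, Ac2O, DMF, 95 °C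
Reagents that add atoms: bis(dimethylamino)methane, CN(C)CN(C)C
Why: Mannich reaction with the iminium ion formed in situ, then β-elimination (α-methylenation); C16 is the only enolisable α-carbon of the ketone, and the alkene can only be exocyclic because C13 is a bridgehead.

Step 15
Reactants: 24 the silyl ether
Product: 25 the target
Conditions: HF·pyridine, pyridine, THF, 0 °C to rt
Reagents that add atoms: none
Why: Buffered fluoride desilylation of the primary TBS ether leaves the acetates, lactone and exocyclic enone intact.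

## Compound list

1 | (tert-butyldimethylsilyloxy)acetaldehyde | O=CCO[Si](C)(C)C(C)(C)C | starting material
2 | 1-(triphenylphosphoranylidene)propan-2-one | CC(=O)C=P(c1ccccc1)(c1ccccc1)c1ccccc1 | starting material
3 | (E)-5-[(tert-butyldimethylsilyl)oxy]pent-3-en-2-one | CC(=O)/C=C/CO[Si](C)(C)C(C)(C)C | intermediate
4 | (E)-1-[(tert-butyldimethylsilyl)oxy]-4-[(triisopropylsilyl)oxy]penta-2,4-diene | C=C(O[Si](C(C)C)(C(C)C)C(C)C)/C=C/CO[Si](C)(C)C(C)(C)C | intermediate
5 | methacrolein | CC(=C)C=O | starting material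
6 | (1R,2S)-2-{[(tert-butyldimethylsilyl)oxy]methyl}-1-methyl-4-[(triisopropylsilyl)oxy]cyclohex-3-ene-1-carbaldehyde (CHO cis to CH2OTBS) | C1=C(O[Si](C(C)C)(C(C)C)C(C)C)CC[C@@](C)(C=O)[C@H]1CO[Si](C)(C)C(C)(C)C | intermediate
7 | 2-{[(tert-butyldimethylsilyl)oxy]methyl}-3-(dimethoxymethyl)-1-methyl-4-oxocyclohexane-1-carbaldehyde (C4, C5 as in 6; C10 epimers) | O=C1CC[C@@](C)(C=O)[C@@H](CO[Si](C)(C)C(C)(C)C)C1C(OC)OC | intermediate
8 | (1R,2R)-2-{[(tert-butyldimethylsilyl)oxy]methyl}-3-(hydroxymethylidene)-1-methyl-4-oxocyclohexane-1-carbaldehyde | O=C1CC[C@@](C)(C=O)[C@@H](CO[Si](C)(C)C(C)(C)C)C1=CO | intermediate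
9 | pent-4-enal | C=CCCC=O | starting material
10 | 3,3-dimethoxyprop-1-ene | C=CC(OC)OC | starting material
11 | (E)-6,6-dimethoxyhex-4-enal | O=CCC/C=C/C(OC)OC | intermediate
12 | methyl acrylate | C=CC(=O)OC | starting material
13 | methyl (E)-3-hydroxy-8,8-dimethoxy-2-methylideneoct-6-enoate (racemic) | C=C(C(=O)OC)C(O)CC/C=C/C(OC)OC | intermediate
14 | methyl (E)-3-[(tert-butoxycarbonyl)oxy]-8,8-dimethoxy-2-methylideneoct-6-enoate (racemic) | C=C(C(=O)OC)C(OC(=O)OC(C)(C)C)CC/C=C/C(OC)OC | intermediate
15 | methyl (3S,6E)-3-[(1S,2R,3R)-2-{[(tert-butyldimethylsilyl)oxy]methyl}-1,3-diformyl-3-methyl-6-oxocyclohexyl]-8,8-dimethoxy-2-methylideneoct-6-enoate | COC(OC)/C=C/CC[C@H](C(=C)C(=O)OC)[C@]1(C=O)C(=O)CC[C@@](C)(C=O)[C@H]1CO[Si](C)(C)C(C)(C)C | intermediate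
16 | 19,20-diol corresponding to 15 (both formyl groups reduced to CH2OH; stereocentres as in 15) | COC(OC)/C=C/CC[C@H](C(=C)C(=O)OC)[C@]1(CO)C(=O)CC[C@@](C)(CO)[C@H]1CO[Si](C)(C)C(C)(C)C | intermediate
17 | 11-{[(tert-butyldimethylsilyl)oxy]methyl}-5-[(3E)-5,5-dimethoxypent-3-en-1-yl]-10-(hydroxymethyl)-10-methyl-4-methylidene-2-oxaspiro[5.5]undecane-3,7-dione (C4, C5, C9, C10 as in the target) | COC(OC)/C=C/CC[C@@H]1C(=C)C(=O)OC[C@]12C(=O)CC[C@@](C)(CO)[C@H]2CO[Si](C)(C)C(C)(C)C | intermediate
18 | 7-hydroxy analogue of 17 (1-OH cis to the lactone CH2O, as in the target) | COC(OC)/C=C/CC[C@@H]1C(=C)C(=O)OC[C@]12[C@@H](O)CC[C@@](C)(CO)[C@H]2CO[Si](C)(C)C(C)(C)C | intermediate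
19 | 1,19-di-O-acetate of 18 | COC(OC)/C=C/CC[C@@H]1C(=C)C(=O)OC[C@]12[C@@H](OC(C)=O)CC[C@@](C)(COC(C)=O)[C@H]2CO[Si](C)(C)C(C)(C)C | intermediate
20 | (2E)-5-[spirolactone]pent-2-enal: 19 with the dimethyl acetal hydrolysed to the aldehyde | O=C/C=C/CC[C@@H]1C(=C)C(=O)OC[C@]12[C@@H](OC(C)=O)CC[C@@](C)(COC(C)=O)[C@H]2CO[Si](C)(C)C(C)(C)C | intermediate
21 | 1α,19-diacetoxy-6-[(tert-butyldimethylsilyl)oxy]-15-hydroxy-17-nor-6,7-seco-ent-kauran-7,20-olide (C15 epimers) | C1C(O)[C@]23C[C@H]1CC[C@H]2[C@]1(COC3=O)[C@@H](OC(C)=O)CC[C@@](C)(COC(C)=O)[C@H]1CO[Si](C)(C)C(C)(C)C | intermediate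
22 | 1α,19-diacetoxy-6-[(tert-butyldimethylsilyl)oxy]-15-oxo-17-nor-6,7-seco-ent-kauran-7,20-olide | C1C(=O)[C@]23C[C@H]1CC[C@H]2[C@]1(COC3=O)[C@@H](OC(C)=O)CC[C@@](C)(COC(C)=O)[C@H]1CO[Si](C)(C)C(C)(C)C | intermediate
23 | 17-(dimethylamino) derivative of the 15-ketone (16-CH2NMe2 Mannich base, C16 epimers) | CN(C)CC1C(=O)[C@]23C[C@H]1CC[C@H]2[C@]1(COC3=O)[C@@H](OC(C)=O)CC[C@@](C)(COC(C)=O)[C@H]1CO[Si](C)(C)C(C)(C)C | intermediate
24 | 1α,19-diacetoxy-6-[(tert-butyldimethylsilyl)oxy]-15-oxo-6,7-seco-ent-kaur-16-en-7,20-olide | C=C1C(=O)[C@]23C[C@H]1CC[C@H]2[C@]1(COC3=O)[C@@H](OC(C)=O)CC[C@@](C)(COC(C)=O)[C@H]1CO[Si](C)(C)C(C)(C)C | intermediate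
25 | 1α,19-diacetoxy-6-hydroxy-15-oxo-6,7-seco-ent-kaur-16-en-7,20-olide (CNP0105570.2) | C=C1C(=O)[C@]23C[C@H]1CC[C@H]2[C@]1(COC3=O)[C@@H](OC(C)=O)CC[C@@](C)(COC(C)=O)[C@H]1CO | target

## Step count and risks

Total step count: 15. Longest linear sequence: 12 steps (steps 1–4, then 8–15); the side-chain fragment (steps 5–7) joins at step 8.

**Most likely to fail, 1: step 12 (reductive bicyclisation).** The enal may simply be reduced, or the C8 enolate may be protonated before the aldol. The fallback sets out from 20 and comes back at 22, bypassing 21. Pinnick oxidation of 20 (NaClO2, NaH2PO4, 2-methylbut-2-ene) gives the (E)-enoic acid F1, which is esterified with phenol (EDC, DMAP) to the phenyl enoate F2. F2 is treated with SmI2 and HMPA in THF at −78 °C with no proton donor, so that reductive β,β′-coupling leaves a bis-enolate. On warming, the aryl ester enolate loses phenoxide to give a ketene, which the C8 lactone enolate acylates, giving ketone 22 directly. This removes the reducible aldehyde and the need for a selective protonation.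

**Most likely to fail, 2: step 8 (allylic alkylation).** The nucleophile is hindered, the carbonate is alkyl-substituted, and O-alkylation may compete. The fallback sets out from 8 and 13 and comes back at 15. Alcohol 13 is converted with CBr4/PPh3 (allylic transposition) into the (2Z)-allylic bromide F3. The hydroxymethylene oxygen of 8 is alkylated with F3 (K2CO3, acetone) to give the allyl vinyl ether F4. Heating F4 in toluene at 110 °C effects a Claisen rearrangement through a chair on the face of C10 anti to the CH2OTBS group, giving 15; if the C9 epimer results, the (2E)-bromide is used instead.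

**Most likely to fail, 3: step 3 (Diels–Alder).** The formyl-endo preference of methacrolein with this acyclic diene, and hence the C4/C5 relationship, is not certain. The fallback sets out from 4 and 12 and comes back at 6. Diene 4 and methyl acrylate 12 undergo a Diels–Alder reaction catalysed by the AlBr3-activated form of the enantiomeric (S)-oxazaborolidine, which is reliably endo and sets C5, giving the ester cycloadduct F5. Enolisation with LiN(iPr)2 in THF at −78 °C and methylation with MeI put the methyl group trans to the neighbouring CH2OTBS group, giving the quaternary ester F6. Reduction with iBu2AlH in CH2Cl2 at −78 °C gives aldehyde 6.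

Further compounds
F1 | step 12 | (2E)-enoic acid from oxidation of the aldehyde of 20 | OC(=O)/C=C/CC[C@@H]1C(=C)C(=O)OC[C@]12[C@@H](OC(C)=O)CC[C@@](C)(COC(C)=O)[C@H]2CO[Si](C)(C)C(C)(C)C
F2 | step 12 | phenyl (2E)-enoate of F1 | O=C(Oc1ccccc1)/C=C/CC[C@@H]1C(=C)C(=O)OC[C@]12[C@@H](OC(C)=O)CC[C@@](C)(COC(C)=O)[C@H]2CO[Si](C)(C)C(C)(C)C
F3 | step 8 | methyl (2Z,6E)-2-(bromomethyl)-8,8-dimethoxyocta-2,6-dienoate | COC(=O)/C(CBr)=C/CC/C=C/C(OC)OC
F4 | step 8 | O-allyl enol ether of 8 with F3 (allyl vinyl ether) | O=C1CC[C@@](C)(C=O)[C@@H](CO[Si](C)(C)C(C)(C)C)C1=COC/C(C(=O)OC)=C\CC/C=C/C(OC)OC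
F5 | step 3 | methyl 2-{[(tert-butyldimethylsilyl)oxy]methyl}-4-[(triisopropylsilyl)oxy]cyclohex-3-ene-1-carboxylate (C5 as in 6; mainly the cis ester) | C1=C(O[Si](C(C)C)(C(C)C)C(C)C)CCC(C(=O)OC)[C@H]1CO[Si](C)(C)C(C)(C)C
F6 | step 3 | methyl (1R,2S)-2-{[(tert-butyldimethylsilyl)oxy]methyl}-1-methyl-4-[(triisopropylsilyl)oxy]cyclohex-3-ene-1-carboxylate | C1=C(O[Si](C(C)C)(C(C)C)C(C)C)CC[C@@](C)(C(=O)OC)[C@H]1CO[Si](C)(C)C(C)(C)C
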